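## Retrosynthetic overview

- The last step is global deacetylation of pentaacetate 22. The two flavan units are joined through the ether oxygen before the lower unit exists as a ring.
- Key disconnection (lower unit, ring C): O-1–C-2 and C-4a–C-4 are cut together. This gives a pyrogallol silyl ether and a C-2/C-3/C-4 chain at the oxidation level of a trans-α,β-epoxy cinnamaldehyde, whose aldehyde carbon (C-4) is held as an oxocarbenium ion on O-4 of the finished upper unit.
- Enabling feature: in the lower unit, ring A is a pyrogallol ring in which C-4a is ortho to the ring oxygen O-1 (on C-8a) and para to O-7, so O-1/C-8a/C-4a is a phenol 1,3-O,C-dinucleophile. In ring C, C-4 is an aldehyde-derived ether carbon flanked by the C-3 carbinol and the benzylic C-2–O-1 bond, so C-4/C-3/C-2 is a 1,3-dielectrophile.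
- Upper unit (all-cis, 2R,3R,4R): a flavanone from asymmetric conjugate addition to a chromone, then the flav-3-ene, then Woodward cis-hydroxylation, which delivers the 3-acetate with free 4-OH directly.
- Order of ring formation: upper pyranone ring (step 1), upper stereocentres (steps 3–6), epoxide of the three-carbon unit (step 9), lower pyran ring last (step 11).

Key step: step 11

Assumption: (R)-t-BuPyOX is taken to give the (2S)-flavanone (step 3) and the (S)-diarylprolinol silyl ether the (2S,3R)-epoxy aldehyde (step 9, H2O2 attacking the face of the E-iminium ion away from the silyloxydiarylmethyl group); if a rotation check on 6 or 16 shows the other sense, the other enantiomer of that ligand or catalyst is used.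

## Route

Step 1
Reactants: 1 2',3',4'-trihydroxyacetophenone
Product: 3 7,8-dihydroxy-4H-chromen-4-one, via 4-ethoxybenzopyrylium perchlorate 2 (not isolated)
Conditions: HC(OEt)3 (excess), 70% HClO4 (1.1 equiv), 0 °C → rt; then H2O, 80 °C
Reagents that add atoms: triethyl orthoformate CCOC(OCC)OCC (C-2); water O (carbonyl oxygen on hydrolysis of the ethoxypyrylium salt)
Why: Acid-promoted C-formylation of the methyl ketone by the diethoxycarbenium ion and ring closure onto the ortho phenol give the 4-ethoxybenzopyrylium salt, whose hydrolysis gives the chromone (orthoformate–perchloric acid chromone synthesis); any catechol orthoformate is cleaved in the aqueous stage.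

Step 2
Reactants: 3 7,8-dihydroxy-4H-chromen-4-one
Product: 4 4-oxo-4H-chromene-7,8-diyl diacetate
Conditions: Ac2O, pyridine, DMAP (cat.), rt
Reagents that add atoms: acetic anhydride CC(=O)OC(C)=O
Why: Standard O-acetylation of the catechol; the acetates make ring A electron-poor for the later cation chemistry and are the only protecting groups of the route.

Step 3
Reactants: 4 4-oxo-4H-chromene-7,8-diyl diacetate; 5 4-acetoxyphenylboronic acid
Product: 6 (2S)-2-(4-acetoxyphenyl)-4-oxochroman-7,8-diyl diacetate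
Conditions: Pd(OCOCF3)2 (5 mol %), (R)-t-BuPyOX (6 mol %), NH4PF6 (30 mol %), H2O (5 equiv), ClCH2CH2Cl, 60 °C
Reagents that add atoms: none
Why: Palladium-catalysed asymmetric conjugate addition of an arylboronic acid to a chromone with a pyridine-oxazoline ligand, a reaction type that tolerates aryl esters; the ligand controls the face of aryl transfer and sets C-2 as S.

Step 4
Reactants: 6 (2S)-flavanone triacetate
Product: 7 (2S,4S)-2-(4-acetoxyphenyl)-4-hydroxychroman-7,8-diyl diacetate (2,4-cis)
Conditions: NaBH4, CeCl3·7H2O, MeOH/THF, −40 °C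
Reagents that add atoms: none
Why: Luche reduction of the aryl ketone is fast at low temperature, so the aryl acetates should survive; axial hydride attack should give mainly the 2,4-cis alcohol, and C-4 is erased in the next step in any case.

Step 5
Reactants: 7 (2S,4S)-flavan-4-ol triacetate
Product: 8 (2S)-2-(4-acetoxyphenyl)-2H-chromene-7,8-diyl diacetate
Conditions: Burgess reagent, toluene/THF, 50 °C, dark
Reagents that add atoms: none
Why: Burgess dehydration (syn elimination of the C-4 sulfamate with H-3) under neutral conditions gives the 2H-chromene without touching C-2; light and heat are avoided to prevent electrocyclic ring opening.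

Step 6
Reactants: 8 (2S)-flav-3-ene triacetate
Product: 11 (2R,3R,4R)-2-(4-acetoxyphenyl)-4-hydroxychroman-3,7,8-triyl triacetate (all-cis), via trans-iodoacetate 9 (not isolated), via acetoxonium acetate 10 (not isolated)
Conditions: I2 (1.05 equiv), AgOAc (2.2 equiv), AcOH, rt, dark; then H2O (1.5 equiv), 60 °C
Reagents that add atoms: silver acetate CC(=O)[O-].[Ag+]; water O
Why: Woodward cis-hydroxylation: the iodonium ion forms anti to the C-2 aryl group, acetate opens it at benzylic C-4, the neighbouring acetate displaces iodide with inversion at C-3, and hydrolysis of the cis-fused acetoxonium ion leaves both oxygens syn to the aryl group (all-cis) with the ester on the axial O-3 and the 4-OH free.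

Step 7
Reactants: 11 all-cis 3-acetate 4-ol
Product: 12 4-O-trimethylsilyl ether of 11
Conditions: TMSCl, imidazole, CH2Cl2, 0 °C; used without chromatography
Reagents that add atoms: chlorotrimethylsilane C[Si](C)(C)Cl
Why: Routine silylation of the secondary benzylic alcohol; the TMS ether is the alkoxy donor for oxocarbenium formation in step 11.

Step 8
Reactants: 13 4-acetoxybenzaldehyde; 14 (triphenylphosphoranylidene)acetaldehyde
Product: 15 (E)-3-(4-acetoxyphenyl)prop-2-enal
Conditions: toluene, 80 °C
Reagents that add atoms: none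
Why: Wittig reaction of the stabilised formylmethylene ylide gives the E-enal.

Step 9
Reactants: 15 (E)-4-acetoxycinnamaldehyde
Product: 16 (2S,3R)-3-(4-acetoxyphenyl)oxirane-2-carbaldehyde (trans)
Conditions: (S)-2-{bis[3,5-bis(trifluoromethyl)phenyl][(trimethylsilyl)oxy]methyl}pyrrolidine (10 mol %), 35% aq. H2O2 (1.3 equiv), CH2Cl2, rt; used crude
Reagents that add atoms: hydrogen peroxide OO
Why: Organocatalytic asymmetric epoxidation of an enal through its iminium ion (conjugate addition of H2O2, then ring closure of the enamine onto the peroxide oxygen); the catalyst shields one face of the E-iminium ion and sets both epoxide carbons, trans.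

Step 10
Reactants: 17 pyrogallol
Product: 18 1,2,3-tris(trimethylsilyloxy)benzene
Conditions: (Me3Si)2NH (2 equiv), TMSCl (cat.), 110 °C, neat; distillation
Reagents that add atoms: hexamethyldisilazane C[Si](C)(C)N[Si](C)(C)C
Why: Exhaustive O-silylation gives a soluble, symmetric pyrogallol donor.

Step 11
Reactants: 12 upper-unit 4-O-TMS ether; 16 (2S,3R)-epoxy aldehyde; 18 1,2,3-tris(trimethylsilyloxy)benzene
Product: 22 pentaacetate of the target (upper unit 3,7,8,4'-tetra-O-acetyl; lower unit 4'-O-acetyl with free 3-OH and 7,8-catechol), via mixed silyl acetal 19 (not isolated), via oxocarbenium triflate 20 (not isolated), via Friedel–Crafts adduct 21 (not isolated)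
Conditions: 12 (1.0 equiv), 16 (1.2 equiv), TMSOTf (0.2 equiv), 4 Å MS, CH2Cl2, −78 °C, 30 min; then 18 (2.5 equiv), −78 → −40 °C; Et3N; then NH4F, MeOH, 0 °C
Reagents that add atoms: none
Why: Proposed new method: TMSOTf converts silyl ether 12 and aldehyde 16 into the mixed silyl acetal 19 and then the O-(flavan-4-yl) oxocarbenium ion 20 (the first half of a silyl-modified Sakurai three-component coupling, with the arene in the role of the allylsilane), C-4 of the symmetric pyrogallol silyl ether 18 attacks 20 to give 21, and the flanking aryl O–SiMe3 then opens the Lewis-acid-activated epoxide at the benzylic carbon, so that C-4a–C-4 and O-1–C-2 form in one flask as a formal [3+3] annulation. The closest known reaction types are additions of carbon nucleophiles to oxocarbenium ions made from aldehydes and silyl ethers, Felkin–Anh additions to α,β-epoxy aldehydes, and the acid-catalysed cyclisation of 2-hydroxyaryl epoxides to flavan-3-ols. The one ring that closes, the lower pyran ring, closes in the 6-endo-tet mode by SN2-like attack of O-1 on C-2 with inversion, preferred over 5-exo because C-2 is benzylic while C-3 is flanked by the hindered ether carbon. C-4 is set in the C–C bond formation by Felkin–Anh (Cornforth) control, the arene adding anti to the epoxide C–O bond to give the erythro, later 3,4-cis, relation; C-2 is set by inversion of the R epoxide carbon (2,3-trans) and C-3 is carried over from 16. The step needs ortho C-alkylation, which the C2v-symmetric donor secures because its only activated carbons, C-4 and C-6, are each ortho to one oxygen and para to another; it also needs both benzylic C-4–O bonds to stay intact, which the acetates on ring A of the upper unit (a poor flavan-4-yl cation, so 20 should not fragment), the 5-deoxy pyrogallol-type ring A of the new unit, −78 °C and catalytic acid are meant to secure.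

Step 12
Reactants: 22 pentaacetate
Product: 23 (2R,3R,4R)-2-(4-hydroxyphenyl)-4-{[(2S,3R,4R)-3,7,8-trihydroxy-2-(4-hydroxyphenyl)chroman-4-yl]oxy}chroman-3,7,8-triol (target)
Conditions: N2H4·H2O (12 equiv), degassed THF/MeOH (1:1), 0 °C → rt, Ar; AcOH to pH 6; Sephadex LH-20 (MeOH)
Reagents that add atoms: none
Why: Hydrazinolysis of the four aryl acetates and the one alkyl acetate under near-neutral, reducing conditions, which should keep the catechols from oxidation and the bis-benzylic ether from ionisation or quinone-methide cleavage; no stereocentre is touched.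

## Compound list

1 | 2',3',4'-trihydroxyacetophenone (gallacetophenone) | CC(=O)c1ccc(O)c(O)c1O | starting material
2 | 4-ethoxy-7,8-dihydroxychromenylium perchlorate | CCOc1cc[o+]c2c(O)c(O)ccc12.[O-]Cl(=O)(=O)=O | intermediate
3 | 7,8-dihydroxy-4H-chromen-4-one | O=c1ccoc2c(O)c(O)ccc12 | intermediate
4 | 4-oxo-4H-chromene-7,8-diyl diacetate | O=c1ccoc2c(OC(C)=O)c(OC(C)=O)ccc12 | intermediate
5 | 4-acetoxyphenylboronic acid | CC(=O)Oc1ccc(B(O)O)cc1 | starting material
6 | (2S)-2-(4-acetoxyphenyl)-4-oxochroman-7,8-diyl diacetate | CC(=O)Oc1ccc([C@H]2Oc3c(ccc(OC(C)=O)c3OC(C)=O)C(=O)C2)cc1 | intermediate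
7 | (2S,4S)-2-(4-acetoxyphenyl)-4-hydroxychroman-7,8-diyl diacetate (2,4-cis) | CC(=O)Oc1ccc([C@H]2Oc3c(ccc(OC(C)=O)c3OC(C)=O)[C@@H](O)C2)cc1 | intermediate
8 | (2S)-2-(4-acetoxyphenyl)-2H-chromene-7,8-diyl diacetate | CC(=O)Oc1ccc([C@H]2Oc3c(ccc(OC(C)=O)c3OC(C)=O)C=C2)cc1 | intermediate
9 | (2R,3R,4R)-2-(4-acetoxyphenyl)-3-iodochroman-4,7,8-triyl triacetate (2α-aryl, 3β-iodo, 4α-acetoxy) | CC(=O)Oc1ccc([C@H]2Oc3c(ccc(OC(C)=O)c3OC(C)=O)[C@@H](OC(C)=O)[C@@H]2I)cc1 | intermediate
10 | cis-fused 2-methyl-1,3-dioxolan-2-ylium ion bridging O-3 and O-4 on the α face (same face as the aryl group), acetate salt | CC(=O)Oc1ccc([C@H]2Oc3c(ccc(OC(C)=O)c3OC(C)=O)[C@H]4OC(C)=[O+][C@H]42)cc1.CC(=O)[O-] | intermediate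
11 | (2R,3R,4R)-2-(4-acetoxyphenyl)-4-hydroxychroman-3,7,8-triyl triacetate (all-cis; 2α-aryl, 3α-OAc, 4α-OH) | CC(=O)Oc1ccc([C@H]2Oc3c(ccc(OC(C)=O)c3OC(C)=O)[C@@H](O)[C@H]2OC(C)=O)cc1 | intermediate
12 | 4-O-trimethylsilyl ether of 11 (same spatial arrangement; 2R,3S,4R by the sequence rule) | CC(=O)Oc1ccc([C@H]2Oc3c(ccc(OC(C)=O)c3OC(C)=O)[C@@H](O[Si](C)(C)C)[C@H]2OC(C)=O)cc1 | intermediate
13 | 4-acetoxybenzaldehyde | CC(=O)Oc1ccc(C=O)cc1 | starting material
14 | (triphenylphosphoranylidene)acetaldehyde | O=CC=P(c1ccccc1)(c1ccccc1)c1ccccc1 | starting material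
15 | (E)-3-(4-acetoxyphenyl)prop-2-enal | CC(=O)Oc1ccc(/C=C/C=O)cc1 | intermediate
16 | (2S,3R)-3-(4-acetoxyphenyl)oxirane-2-carbaldehyde (trans) | O=C[C@H]1O[C@@H]1c1ccc(OC(C)=O)cc1 | intermediate
17 | pyrogallol (benzene-1,2,3-triol) | Oc1cccc(O)c1O | starting material
18 | 1,2,3-tris(trimethylsilyloxy)benzene | C[Si](C)(C)Oc1cccc(O[Si](C)(C)C)c1O[Si](C)(C)C | intermediate
19 | mixed acetal of 16 with O-4 of the upper unit and OSiMe3 on the former aldehyde carbon (both epimers at that carbon; other centres as in 12 and 16) | CC(=O)Oc1ccc([C@H]2Oc3c(ccc(OC(C)=O)c3OC(C)=O)[C@@H](OC(O[Si](C)(C)C)[C@H]4O[C@@H]4c5ccc(OC(C)=O)cc5)[C@H]2OC(C)=O)cc1 | intermediate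
20 | O-(upper-unit flavan-4-yl) oxocarbenium ion of the epoxy aldehyde, triflate | CC(=O)Oc1ccc([C@H]2Oc3c(ccc(OC(C)=O)c3OC(C)=O)[C@@H]([O+]=C[C@H]4O[C@@H]4c5ccc(OC(C)=O)cc5)[C@H]2OC(C)=O)cc1.[O-]S(=O)(=O)C(F)(F)F | intermediate
21 | Friedel–Crafts adduct: upper unit–O–CH[2,3,4-tris(trimethylsilyloxy)phenyl]–(trans-epoxide)–4-acetoxyphenyl, ether carbon erythro to the epoxide | CC(=O)Oc1ccc([C@H]2Oc3c(ccc(OC(C)=O)c3OC(C)=O)[C@@H](O[C@H](c4ccc(O[Si](C)(C)C)c(O[Si](C)(C)C)c4O[Si](C)(C)C)[C@H]5O[C@@H]5c6ccc(OC(C)=O)cc6)[C@H]2OC(C)=O)cc1 | intermediate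
22 | pentaacetate of the target: upper unit (2R,3R,4R) 3,7,8,4'-tetra-O-acetyl; lower unit (2S,3R,4R) 4'-O-acetyl, 3-OH and 7,8-OH free | CC(=O)Oc1ccc([C@H]2Oc3c(ccc(OC(C)=O)c3OC(C)=O)[C@@H](O[C@@H]3c4ccc(O)c(O)c4O[C@@H](c4ccc(OC(C)=O)cc4)[C@@H]3O)[C@H]2OC(C)=O)cc1 | intermediate
23 | (2R,3R,4R)-2-(4-hydroxyphenyl)-4-{[(2S,3R,4R)-3,7,8-trihydroxy-2-(4-hydroxyphenyl)chroman-4-yl]oxy}chroman-3,7,8-triol | Oc1ccc([C@H]2Oc3c(ccc(O)c3O)[C@@H](O[C@@H]3c4ccc(O)c(O)c4O[C@@H](c4ccc(O)cc4)[C@@H]3O)[C@H]2O)cc1 | target

## Summary and risks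

Total step count: 12. Longest linear sequence: 9 steps (steps 1–7, 11, 12).

**Step 11 (proposed new method).**
What may go wrong:
- the hindered silyl ether 12 may fail to engage the aldehyde, so that 18 adds to free 16;
- facial control at C-4 by the epoxide may be opposed by the chiral upper unit;
- the oxocarbenium ion may fragment, or the new benzylic ether may ionise on warming;
- the epoxide may rearrange before O-1 closes the ring.

Fallback (known chemistry; sets out from 4 and 11, comes back at 23): the interflavan ether is made by reductive etherification, so that the ether oxygen comes from a cis-diol of the lower unit and C-4 of the upper unit is set by hydride. Chromone 4 and boronic acid 5 with (S)-t-BuPyOX under the conditions of step 3 give the (R)-flavanone triacetate F1. Luche reduction gives the (2R,4R)-flavan-4-ol F2, and Burgess dehydration gives the (R)-flav-3-ene F3. OsO4 (cat.)/NMO adds anti to the aryl group to give the 2,3-trans-3,4-cis diol F4. Its dibutylstannylene acetal (Bu2SnO, toluene, reflux) is acetylated at the equatorial O-3 (AcCl, 0 °C) to give the 3-acetate F5, which is silylated (TMSCl, imidazole) to the 4-O-trimethylsilyl ether F6. In parallel, alcohol 11 is oxidised (Dess–Martin periodinane, NaHCO3, CH2Cl2) to the 2,3-cis-3-acetoxyflavan-4-one F7. F7 and F6 with Et3SiH and TMSOTf (CH2Cl2, −78 → −40 °C) should give, by axial hydride delivery anti to the axial 3-acetoxy group, the all-cis upper unit in the octaacetate F8. Hydrazinolysis as in step 12 then gives 23.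

**Step 6.**
What may go wrong: acetyl migration between O-3 and O-4 in warm acetic acid, incomplete facial control in iodonium formation, and silver-assisted ionisation at C-4 with loss of the trans relation of iodide and acetate.

Fallback (sets out from 8, comes back at 11): the two inversions are done one at a time through an epoxide. Dimethyldioxirane (acetone, 0 °C) epoxidises 8 anti to the aryl group to the 3β,4β-epoxide F9. Acetic acid opens it at benzylic C-4 with inversion to the trans 4α-acetoxy-3β-ol F10. Tf2O/pyridine (CH2Cl2, −20 °C) turns the 3β-OH into a triflate, which the neighbouring acetate displaces with inversion; aqueous NaHCO3 then hydrolyses the acetoxonium ion (the cation of 10) to 11.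

**Step 9.**
What may go wrong: perhydrolysis of the aryl acetate, hydrate or oligomer formation and partial epimerisation of the sensitive epoxy aldehyde on handling, and enantioselectivity below what the coupling needs.

Fallback (sets out from 15, comes back at 16): directed epoxidation of the allylic alcohol in place of iminium catalysis. Luche reduction (NaBH4, CeCl3·7H2O, MeOH, −40 °C) gives the (E)-cinnamyl alcohol F11. Sharpless asymmetric epoxidation (Ti(OiPr)4, D-(−)-diisopropyl tartrate, t-BuOOH, 4 Å MS, CH2Cl2, −20 °C) gives the (2R,3R)-epoxy alcohol F12. Dess–Martin oxidation (NaHCO3, CH2Cl2, 0 °C) gives 16.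

## Further compounds

F1 | step 11 | (2R)-2-(4-acetoxyphenyl)-4-oxochroman-7,8-diyl diacetate | CC(=O)Oc1ccc([C@@H]2Oc3c(ccc(OC(C)=O)c3OC(C)=O)C(=O)C2)cc1
F2 | step 11 | (2R,4R)-2-(4-acetoxyphenyl)-4-hydroxychroman-7,8-diyl diacetate | CC(=O)Oc1ccc([C@@H]2Oc3c(ccc(OC(C)=O)c3OC(C)=O)[C@H](O)C2)cc1
F3 | step 11 | (2R)-2-(4-acetoxyphenyl)-2H-chromene-7,8-diyl diacetate | CC(=O)Oc1ccc([C@@H]2Oc3c(ccc(OC(C)=O)c3OC(C)=O)C=C2)cc1
F4 | step 11 | (2S,3R,4R)-2-(4-acetoxyphenyl)-3,4-dihydroxychroman-7,8-diyl diacetate (2,3-trans-3,4-cis) | CC(=O)Oc1ccc([C@@H]2Oc3c(ccc(OC(C)=O)c3OC(C)=O)[C@@H](O)[C@H]2O)cc1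
F5 | step 11 | (2S,3R,4R)-2-(4-acetoxyphenyl)-4-hydroxychroman-3,7,8-triyl triacetate | CC(=O)Oc1ccc([C@@H]2Oc3c(ccc(OC(C)=O)c3OC(C)=O)[C@@H](O)[C@H]2OC(C)=O)cc1
F6 | step 11 | 4-O-trimethylsilyl ether of F5 | CC(=O)Oc1ccc([C@@H]2Oc3c(ccc(OC(C)=O)c3OC(C)=O)[C@@H](O[Si](C)(C)C)[C@H]2OC(C)=O)cc1
F7 | step 11 | (2R,3S)-2-(4-acetoxyphenyl)-4-oxochroman-3,7,8-triyl triacetate (2,3-cis) | CC(=O)Oc1ccc([C@H]2Oc3c(ccc(OC(C)=O)c3OC(C)=O)C(=O)[C@H]2OC(C)=O)cc1
F8 | step 11 | octaacetate of the target (all six phenols and both 3-OH acetylated) | CC(=O)Oc1ccc([C@H]2Oc3c(ccc(OC(C)=O)c3OC(C)=O)[C@@H](O[C@@H]3c4ccc(OC(C)=O)c(OC(C)=O)c4O[C@@H](c4ccc(OC(C)=O)cc4)[C@@H]3OC(C)=O)[C@H]2OC(C)=O)cc1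
F9 | step 6 | 3β,4β-epoxide of 8 (oxirane anti to the 2α-aryl group) | CC(=O)Oc1ccc([C@H]2Oc3c(ccc(OC(C)=O)c3OC(C)=O)[C@@H]4O[C@@H]42)cc1
F10 | step 6 | 2α-(4-acetoxyphenyl)-3β-hydroxychroman-4α,7,8-triyl triacetate (2,3-trans-3,4-trans) | CC(=O)Oc1ccc([C@H]2Oc3c(ccc(OC(C)=O)c3OC(C)=O)[C@@H](OC(C)=O)[C@@H]2O)cc1
F11 | step 9 | (E)-4-(3-hydroxyprop-1-en-1-yl)phenyl acetate | CC(=O)Oc1ccc(/C=C/CO)cc1
F12 | step 9 | [(2R,3R)-3-(4-acetoxyphenyl)oxiran-2-yl]methanol | OC[C@H]1O[C@@H]1c1ccc(OC(C)=O)cc1
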